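There are 5 questions on one charge: how much target each of 4 set-ups holds at its end or outlet, and which leads.

| flask | substrate | partner | remark | time |
|---|---|---|---|---|
| alder | 0.39 M | 0.39 M | run made earlier |  |
| maple | 0.39 M | 0.26 M | run made earlier |  |
| birch | 0.39 M | 0.58 M | run made earlier |  |
| epsilon | 0.39 M (fed, over 5.00 min) | 0.390 M | all but substrate at the start; substrate goes in evenly over 5.00 min, the run ends at 5.0 min | 5.0 min |
| zeta | 0.39 M | 0.390 M | a closed flask charged with all of it at once and left for 5.0 min | 5.0 min |
| beta | 0.39 M | 0.390 M | a single well-mixed tank run continuously and read at steady state, 5.0 min in it on average |  |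
| theta | 0.39 M | 0.390 M (fed, over 5.00 min) | all but partner at the start; partner goes in evenly over 5.00 min, the run ends at 5.0 min | 5.0 min |

| run | time / min | target / % | substrate / % |
|---|---|---|---|
| alder | 0.417 | 2 | 92 |
| alder | 0.667 | 11 | 86 |
| alder | 1.00 | 14 | 77 |
| alder | 1.33 | 17 | 75 |
| alder | 2.00 | 23 | 67 |
| alder | 3.00 | 29 | 60 |
| alder | 5.00 | 35 | 45 |
| maple | 0.500 | 6 | 91 |
| maple | 0.667 | 7 | 89 |
| maple | 1.00 | 9 | 85 |
| maple | 1.50 | 14 | 76 |
| maple | 2.50 | 19 | 67 |
| maple | 4.00 | 25 | 61 |
| maple | 6.00 | 27 | 47 |
| birch | 0.333 | 10 | 89 |
| birch | 1.00 | 17 | 74 |
| birch | 1.50 | 25 | 63 |
| birch | 2.50 | 36 | 53 |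
| birch | 4.00 | 45 | 44 |
| birch | 5.00 | 48 | 39 |
| birch | 6.00 | 49 | 34 |

(each reading ± 1.5 percentage points)

- the set-up with the highest amount of target at the outlet or at the end, in percent of the substrate put in ("none" if the first two lie within 2 percentage points) (epsilon / zeta / beta / theta / none)
- amount of target at the outlet or at the end, in percent of the substrate put in, epsilon
- amount of target at the outlet or at the end, in percent of the substrate put in, zeta
- amount of target at the outlet or at the end, in percent of the substrate put in, beta
- amount of target at the outlet or at the end, in percent of the substrate put in, theta

- the stated concentrations are those of everything mixed, before any reaction; amounts are the same in each set-up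
- what was read earlier has a scatter of 1.5 percentage points, one standard deviation
- the feed brings no volume worth counting
- the earlier runs were made in a closed, stirred flask

Two chemists differ. The first watches the split (a selectivity factor): target made per substrate lost elsewhere, the loss being 20.0% of the charge at alder's last reading. If target goes as substrate times partner and the loss as substrate squared, the split is a constant times mean partner over mean substrate. Replace each curve by the mean of its ends and count partner used as equal to target, and alder's last reading gives 1.54 for this split constant. Maple's last reading gives 1.44 and birch's 1.55. Taking a mean substrate of half its charge and partner at its charge, the first chemist estimates epsilon's split at 3.08, higher than the 1.75 read for alder, and so bets on epsilon.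

The second answers that a split says nothing of how much has reacted, and zeta repeats alder, which shows 35% at its last reading. My own reckoning sides with the second. Alder consumed 55.0% at a mean substrate of 72.5%. Scaled to a mean of half the charge, my estimate of epsilon's consumption is 37.9%, and the estimated split sends 75.5% of that to target, which gives 28.6%, less than alder's last reading.

The forecast is the second chemist's: zeta first, with zeta 36%, beta 27%, epsilon 25% (below my figure) and theta 22%. Its ground: “Batch wins clearly because time at high concentration matters most.”

The flask gives zeta 35.3%, the highest, then beta 26.5%, epsilon 24.4% and theta 21.4%.

    substrate + partner ⇌ isomer of the product (K = 245 /M, k = 8.28 × 10⁻⁵ /M/s)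
    substrate + partner ⇌ target (K = 6.10 /M, k = 0.00734 /M/s)
    2 substrate → self-condensation product (k = 0.00165 /M/s)
    partner → decomposed reagent (k = 1.22 × 10⁻⁴ /s)

The first chemist keeps the split: target over self-condensation product is 3.41 in epsilon against 2.02 in zeta, while the constant, with the means of the ends of epsilon's substrate and partner, estimates 3.88 for epsilon. The forecast would fall if the order turned, and at 50.0 min epsilon's 30.7% does pass zeta's 29.9%, though inside the margin of 2 percentage points. In zeta, substrate's half-life by the forward making of target alone, with partner as charged, is 4.0 min, against 95 min for partner's loss to decomposed reagent alone. Zeta ends with 0.0107 M of decomposed reagent.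

Take theta with 0.97 M of partner: the constant, with partner's mean at half its end amount and substrate's the mean of its ends, gives a split of 2.27. Computed, that flask holds 44.3% target and 19.4% self-condensation product, a ratio of 2.28.

Readings and results stem from a simulated flask for an exercise; the scatter is artificial.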